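## The problem

Compound 28 is a cis-fused bicycle in which a cyclohexane (ring A: C1 the gem-dimethyl carbon, C2 the ring-fusion CH, C8 the methyl-bearing ring-fusion carbon, C9, C10, C11 the CHBr carbon) shares the C2–C8 bond with an oxepene (ring B: C2, C3 methylene, C4=C5 with the hydroxymethyl group on C5, C6 bearing the bromomethyl group, O7, C8). A synthesis has to create the fully substituted ether carbon C8 and close a seven-membered ring through it. Four stereocentres are needed: C6 is remote from ring A and is best set by a reagent-controlled reduction, after which it must dictate C8 during ring closure; C8 can then steer the ring-fusion hydrogen at C2 (cis to the C8 methyl) and, through the conformation of ring A, the bromide at C11 (cis to both). The C4=C5 bond must have C3 cis to C6 before the ring exists, since the alkene is the hinge of the closing chain. Three groups restrict the reagents: the primary bromide is β to O7 (reducing metals expel it together with the ring oxygen, and the free C5 hydroxymethyl oxygen displaces it under base); the C6–O7 bond is allylic; and the C11 bromide is secondary and neopentylic, hard to install by substitution and easy to lose by elimination. The opening lies in ring A: C11 and C8 are para to each other and C8 also carries a methyl group, the pattern of a 4-alkoxy-4-methylcyclohexa-2,5-dienone and therefore of an oxidised 4-methylphenol whose meta substituent becomes C3.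

## Retrosynthesis

**Silyl ether and C11–Br (28 ⇒ 27 ⇒ 25 ⇒ 24).** The O–Si bond of 27 is cut last and the C11–Br bond before it, leading to alcohol 25 and ketone 24. A C11 carbonyl is what a phenol-derived ring A leaves behind, and making the bromide from it at the end keeps the elimination-prone bromide away from every enolate and hydride step. Ketone 24 has one stereocentre fewer. The forward steps need axial hydride delivery, substitution with inversion, and an acidic desilylation (under base the freed C5 hydroxymethyl group would attack the primary bromide).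

**C1 methyl groups and C2–H (24 ⇒ 22 ⇒ 19 ⇒ 18).** Both C1–CH3 bonds and the C2–H bond are traced back to enone 18. Direct double methylation of a saturated ketone would have to choose between C1 and C10; deconjugative dimethylation of 18 would move the double bond into ring B next to C4=C5; dissolving-metal reductive alkylation would destroy the β-alkoxy bromide. Each enolate is therefore generated regiospecifically by hydride conjugate addition: to the exocyclic enone 22 (first methyl from the methylene, second from iodomethane) and, before that, to 18, whose silyl enol ether 19 is methylenated at C1. Enone 18 lacks the quaternary carbon and the C2 stereocentre. The hydride must reach C2 anti to the C8–O7 bond.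

**C9–C10 saturation (18 ⇒ 17).** Removing two hydrogens gives the cross-conjugated dienone 17, the direct product of a phenol dearomatisation. Saturating C9=C10 first leaves a single enone for the C1/C2 chemistry. The forward step must distinguish a disubstituted from a trisubstituted enone double bond and spare C–Br and the allylic ether.

**O7–C8 (17 ⇒ 15), the key cut.** Cutting the tertiary ether bond and re-aromatising ring A gives phenol 15, an open chain on a cresol. Cutting O7–C6 instead would need a tertiary alcohol as nucleophile and gives no aromatic precursor; cutting C–C bonds of ring A would mean building the quaternary ether carbon by alkylation. Phenol 15 has one stereocentre and no ring beyond the arene. The forward reaction must make the C6 hydroxyl attack the para carbon in preference to acetate or solvent and must translate the C6 configuration into that of C8.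

**C6 carbinol and its halide (15 ⇒ 14 ⇒ 13 ⇒ 12).** The phenol is unveiled last from silyl ether 14 under non-basic conditions. The C6 stereocentre comes from catalyst-controlled reduction of bromomethyl ketone 13, itself from chloromethyl ketone 12 by halide exchange. A halo ketone is preferred to bromide opening of a vinyl epoxide, whose regiochemistry (allylic versus terminal carbon) is unreliable. The reduction must differentiate a branched alkenyl group from CH2Br and must not touch the enone double bond.

**C5–C6 (12 ⇒ 9 + 10).** The ketone is disconnected to vinyl iodide 9 and the two-carbon Weinreb amide 10. The alkene geometry is then carried by a configurationally stable alkenyl iodide. Carbometalation of a propargylic bromohydrin would instead place a magnesium alkoxide next to the bromide. The forward step needs iodine–lithium exchange with retention and a mono-addition.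

**C3–aryl bond and the iodoalkene (9 ⇒ 7 + 5; 5 ⇒ 4 ⇒ 2 ⇒ 1; 7 ⇒ 6).** The aryl–CH2 bond is cut to the Grignard reagent of aryl bromide 7 (from phenol 6) and allylic bromide 5. Bromide 5 derives from iodo alcohol 4, the product of hydroxyl-directed trans-hydroalumination and iodination of monosilylated diol 2, made from symmetrical diol 1. The symmetry of 1 removes any regiochemical question. The free hydroxyl of 2 first directs the hydride and then becomes the leaving group for arylation. All carbons of the chain thus come from three commercial compounds (1, 6, 10).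

## Roads not taken

**Alternative 1:** Both C–O bonds of ring B are cut by placing a carbonyl at C6 of a cis-fused bromo decalone A2 (Robinson-annulation chemistry). The forward key step is a Baeyer–Villiger oxidation with a peracid, in which the quaternary C8 migrates to oxygen with retention and gives the seven-membered lactone A1.
- Merits: C8 is set in a carbocycle by well-understood chemistry, and the migration is regioselective and stereospecific. On the security of C8 this road is better than the chosen one, whose facial selectivity is a prediction.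
- Weak points: A1 contains none of the functionality of C4–C6. The alkene, the C5 hydroxymethyl group and the C6 bromomethyl stereocentre would all have to be added to a lactone (enol phosphate coupling, reductive C-alkylation at the lactone carbon), with C6 set late on a flexible ring. The neopentyl bromide would be carried through peracid and enolate steps.
- Comparison: the chosen plan answers the safer C8 of this road with a key-step product 17 that already holds every ring-B carbon, the alkene and the C6 centre.

**Alternative 2:** Only O7–C6 is cut. A diazo β-keto ester A4 bearing the C8 tertiary alcohol is decomposed by a dirhodium tetracarboxylate catalyst, and the carbenoid inserts into the O–H bond to give oxepan-3-one A3.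
- Merits: O–H insertion works with hindered tertiary alcohols and is used for medium-ring ethers, so the ring closure is better precedented than a dearomative seven-membered closure. The C5 ketone is a handle for the alkene.
- Weak points: C6 emerges as a labile β-keto ester carbon carrying an ester where bromomethyl is needed. Reaching 28 would require regioselective enol triflate formation toward C4, introduction of the hydroxymethyl carbon, ester reduction, and bromination of one of two primary alcohols, with the C6 configuration fixed only afterwards. A4 needs its three ring-A stereocentres from a separate sequence, and its C11 silyl ether still requires the invertive bromination.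
- Comparison: the cyclisation is safer, but there is more work after it and no early control of C6. The chosen plan fixes C6 with a catalyst before ring closure and pays with an untested cyclisation.

**Alternative 3:** O7–C8 and C8–CH3 are cut. Hydroxy ketone A6, whose side chain is the same Z-allylic bromohydrin as in 15, is closed to a bicyclic mixed ketal with a silyl triflate and a methoxysilane, and a methylaluminium reagent replaces methoxide through the oxocarbenium ion to give A5.
- Merits: it shares the early C6 control of the chosen plan. Ring A arrives with the gem-dimethyl group, C2–H and the C11 oxygen in place, so only three or four steps follow ring closure, against seven after 17 here. No enone chemistry is run in the presence of CH2Br. In endgame length this road is better.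
- Weak points: C8 is made by intermolecular delivery of methyl to a seven-membered oxocarbenium ion, with no firm basis for the required face (methyl cis to C2–H). Proton loss to an enol ether competes and, toward C2, would erase that centre. C2 is α to the ketone in A6 and can epimerise under the Lewis acid. A6 itself needs an enantioselective synthesis of a 2,2-dimethyl-3-silyloxycyclohexanone and its alkylation with the side chain.
- Comparison: against the shorter endgame, the chosen plan offers ring A free of charge from a commercial cresol and an intramolecular event to set C8.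

Key step: step 10

Assumption: the stereodescriptors of the SMILES are taken literally, so 28 is the (2R,5aR,7S,9aS) isomer with a cis ring fusion. The hydroxymethyl group is carried as its tert-butyldiphenylsilyl ether, and the arene comes from commercial 3-bromo-4-methylphenol.

## Route

Step 1
Reactants: 1 but-2-yne-1,4-diol
Product: 2 4-[(tert-butyldiphenylsilyl)oxy]but-2-yn-1-ol
Conditions: NaH (1.0 equiv), THF, rt; then t-BuPh2SiCl (1.0 equiv), rt
Reagents that add atoms: tert-butyl(chloro)diphenylsilane, CC(C)(C)[Si](Cl)(c1ccccc1)c1ccccc1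
Why: One equivalent of NaH gives the poorly soluble monosodium alkoxide of the symmetrical diol, which is silylated before it equilibrates, so the monosilyl ether should predominate (O-silylation of an alkoxide).

Step 2
Reactants: 2 4-[(tert-butyldiphenylsilyl)oxy]but-2-yn-1-ol
Product: 4 (2Z)-4-[(tert-butyldiphenylsilyl)oxy]-3-iodobut-2-en-1-ol, via cyclic sodium vinylalanate 3 (not isolated)
Conditions: NaAlH2(OCH2CH2OMe)2 (1.6 equiv), THF, 0 °C; then I2, THF, −78 to 0 °C
Reagents that add atoms: iodine, II
Why: Hydroxyl-directed trans-hydroalumination of a propargylic alcohol: the O-bound aluminium hydride delivers hydride to the proximal alkyne carbon and aluminium ends on the distal carbon in the five-membered alanate 3. Iodinolysis with retention should therefore place iodine cis to CH2OH (Z) on the carbon that bears CH2OSi; the cold iodine quench is meant to outrun β-elimination of the silyloxy group.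

Step 3
Reactants: 4 (2Z)-4-[(tert-butyldiphenylsilyl)oxy]-3-iodobut-2-en-1-ol
Product: 5 {[(2Z)-4-bromo-2-iodobut-2-en-1-yl]oxy}(tert-butyl)diphenylsilane
Conditions: CBr4, PPh3, CH2Cl2, 0 °C
Reagents that add atoms: tetrabromomethane, BrC(Br)(Br)Br
Why: Appel bromination of a primary allylic alcohol under neutral conditions; the vinyl iodide, the silyl ether and the alkene geometry should be unaffected.

Step 4
Reactants: 6 3-bromo-4-methylphenol
Product: 7 (3-bromo-4-methylphenoxy)(tert-butyl)dimethylsilane
Conditions: t-BuMe2SiCl, imidazole, DMF, rt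
Reagents that add atoms: tert-butyl(chloro)dimethylsilane, CC(C)(C)[Si](C)(C)Cl
Why: Standard silylation of a phenol; the aryl silyl ether tolerates Grignard formation and is later the most easily cleaved silyl group in the molecule.

Step 5
Reactants: 7 (3-bromo-4-methylphenoxy)(tert-butyl)dimethylsilane; 5 {[(2Z)-4-bromo-2-iodobut-2-en-1-yl]oxy}(tert-butyl)diphenylsilane
Product: 9 tert-butyl{[(2Z)-4-{5-[(tert-butyldimethylsilyl)oxy]-2-methylphenyl}-2-iodobut-2-en-1-yl]oxy}diphenylsilane, via arylmagnesium bromide 8 (not isolated)
Conditions: Mg, THF, 50 °C; then 5, Li2CuCl4 (3 mol%), THF, −30 to 0 °C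
Reagents that add atoms: none
Why: Copper-catalysed coupling of an aryl Grignard reagent with a primary allylic bromide. Attack at the unhindered CH2 (SN2) is expected because the γ carbon is fully substituted and bears iodine; the alkene geometry is retained, and the alkenyl C–I bond does not react with Grignard reagents at this temperature without Pd, Ni or Fe.

Step 6
Reactants: 9 tert-butyl{[(2Z)-4-{5-[(tert-butyldimethylsilyl)oxy]-2-methylphenyl}-2-iodobut-2-en-1-yl]oxy}diphenylsilane; 10 2-chloro-N-methoxy-N-methylacetamide
Product: 12 (3Z)-3-{[(tert-butyldiphenylsilyl)oxy]methyl}-5-{5-[(tert-butyldimethylsilyl)oxy]-2-methylphenyl}-1-chloropent-3-en-2-one, via vinyllithium 11 (not isolated)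
Conditions: t-BuLi (2.1 equiv), Et2O, −78 °C; then 10, −78 to −20 °C; sat. aq. NH4Cl
Reagents that add atoms: none
Why: Iodine–lithium exchange of an alkenyl iodide proceeds with retention at −78 °C, and acylation by the Weinreb amide stops at the ketone because of the chelated tetrahedral adduct (Weinreb ketone synthesis). The chloro amide is used because a C–Cl bond, unlike C–Br, is not exchanged by the organolithium.

Step 7
Reactants: 12 (3Z)-3-{[(tert-butyldiphenylsilyl)oxy]methyl}-5-{5-[(tert-butyldimethylsilyl)oxy]-2-methylphenyl}-1-chloropent-3-en-2-one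
Product: 13 (3Z)-1-bromo-3-{[(tert-butyldiphenylsilyl)oxy]methyl}-5-{5-[(tert-butyldimethylsilyl)oxy]-2-methylphenyl}pent-3-en-2-one
Conditions: LiBr (10 equiv), acetone, rt (resubmitted once)
Reagents that add atoms: lithium bromide, [Li+].[Br-]
Why: Finkelstein halide exchange, fast at the carbonyl-activated CH2; the large excess of bromide should push the equilibrium to the bromo ketone.

Step 8
Reactants: 13 (3Z)-1-bromo-3-{[(tert-butyldiphenylsilyl)oxy]methyl}-5-{5-[(tert-butyldimethylsilyl)oxy]-2-methylphenyl}pent-3-en-2-one
Product: 14 (2R,3Z)-1-bromo-3-{[(tert-butyldiphenylsilyl)oxy]methyl}-5-{5-[(tert-butyldimethylsilyl)oxy]-2-methylphenyl}pent-3-en-2-ol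
Conditions: (R)-2-methyl-CBS-oxazaborolidine (20 mol%), catecholborane (1.5 equiv), toluene, −78 °C
Reagents that add atoms: none
Why: Corey–Bakshi–Shibata reduction: the ketone binds with the branched alkenyl group as the large and CH2Br as the small substituent, and the R catalyst should give the arrangement O → alkenyl → CH2Br anticlockwise with H to the rear, which is 2R because CH2Br outranks alkenyl. Catecholborane at −78 °C reduces only the carbonyl; the configuration would be checked by Mosher ester analysis.

Step 9
Reactants: 14 (2R,3Z)-1-bromo-3-{[(tert-butyldiphenylsilyl)oxy]methyl}-5-{5-[(tert-butyldimethylsilyl)oxy]-2-methylphenyl}pent-3-en-2-ol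
Product: 15 3-[(2Z,4R)-5-bromo-3-{[(tert-butyldiphenylsilyl)oxy]methyl}-4-hydroxypent-2-en-1-yl]-4-methylphenol
Conditions: KHF2 (2.5 equiv), MeOH, rt
Reagents that add atoms: none
Why: Bifluoride in methanol cleaves aryl silyl ethers much faster than alkyl silyl ethers, and the weakly acidic medium cannot close the bromohydrin to an epoxide as a basic deprotection would.

Step 10
Reactants: 15 3-[(2Z,4R)-5-bromo-3-{[(tert-butyldiphenylsilyl)oxy]methyl}-4-hydroxypent-2-en-1-yl]-4-methylphenol
Product: 17 (2R,9aS)-2-(bromomethyl)-3-{[(tert-butyldiphenylsilyl)oxy]methyl}-9a-methyl-5,9a-dihydro-1-benzoxepin-7(2H)-one, via acetoxy(aryloxy)phenyliodane 16 (not isolated)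
Conditions: PhI(OAc)2 (1.1 equiv), (CF3)2CHOH (0.01 M), 0 °C
Reagents that add atoms: none
Why: Proposed new method: ligand exchange of the phenol at trivalent iodine gives 16, and loss of iodobenzene and acetate in the ionising, non-nucleophilic fluoroalcohol generates a phenoxenium-type cation whose para carbon C8 is attacked by the C6 hydroxyl. The closest known reactions are PhI(OAc)2-mediated dearomative spiroetherification and para-quinol ether formation of 4-alkylphenols; new here is that the nucleophile sits on a meta side chain, so a seven-membered ortho-fused ether results. Ring B closes by O7–C8 bond formation, 7-exo-trig with respect to the C8=C9 bond of the cation (C9 stays outside the new ring); the Z alkene and the sp2 carbon C2 leave only the C3–C4 and C5–C6 bonds free to rotate, which should hold the hydroxyl over C8. The new stereocentre C8 is controlled by C6: in a chair-like forming ring the C6 substituent in the alkene plane eclipses the C5 silyloxymethyl group, so hydrogen should take that position and CH2Br the pseudo-axial one, on the face to which the C8 methyl moves (CH2Br cis to CH3, 2R,9aS). The step needs capture by the internal hydroxyl ahead of acetate or solvent and no proton loss from the C8 methyl to a quinone methide; high dilution, low temperature and the absence of any other nucleophile are meant to secure this.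

Step 11
Reactants: 17 (2R,9aS)-2-(bromomethyl)-3-{[(tert-butyldiphenylsilyl)oxy]methyl}-9a-methyl-5,9a-dihydro-1-benzoxepin-7(2H)-one
Product: 18 (2R,9aS)-2-(bromomethyl)-3-{[(tert-butyldiphenylsilyl)oxy]methyl}-9a-methyl-5,8,9,9a-tetrahydro-1-benzoxepin-7(2H)-one
Conditions: H2 (1 atm), RhCl(PPh3)3 (10 mol%), benzene–EtOH, rt
Reagents that add atoms: none
Why: RhCl(PPh3)3 hydrogenates the disubstituted double bond of 4,4-disubstituted cross-conjugated cyclohexadienones and leaves trisubstituted alkenes alone, so the C1=C2 enone and the C4=C5 bond should survive. No hydrogenolysis of C–Br or of the allylic C6–O7 bond is expected with this homogeneous catalyst.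

Step 12
Reactants: 18 (2R,9aS)-2-(bromomethyl)-3-{[(tert-butyldiphenylsilyl)oxy]methyl}-9a-methyl-5,8,9,9a-tetrahydro-1-benzoxepin-7(2H)-one
Product: 19 (2R,5aR,9aS)-2-(bromomethyl)-3-{[(tert-butyldiphenylsilyl)oxy]methyl}-7-{[dimethyl(phenyl)silyl]oxy}-9a-methyl-2,5,5a,8,9,9a-hexahydro-1-benzoxepine
Conditions: [(Ph3P)CuH]6 (5 mol%), PhMe2SiH (1.5 equiv), toluene, rt
Reagents that add atoms: dimethyl(phenyl)silane, C[SiH](C)c1ccccc1
Why: Copper hydride conjugate reduction followed by σ-bond metathesis of the copper enolate with the silane (1,4-hydrosilylation) gives the enol ether regiospecifically on the C1 side. Hydride should add to C2 anti to the pseudo-axial C8–O7 bond, the face not covered by ring B, which sets C2–H cis to the C8 methyl; the alkyl bromide and the isolated alkene are inert to this reagent.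

Step 13
Reactants: 19 (2R,5aR,9aS)-2-(bromomethyl)-3-{[(tert-butyldiphenylsilyl)oxy]methyl}-7-{[dimethyl(phenyl)silyl]oxy}-9a-methyl-2,5,5a,8,9,9a-hexahydro-1-benzoxepine
Product: 22 (2R,5aR,9aS)-2-(bromomethyl)-3-{[(tert-butyldiphenylsilyl)oxy]methyl}-9a-methyl-6-methylidene-5,5a,6,8,9,9a-hexahydro-1-benzoxepin-7(2H)-one, via Mannich base 20 (not isolated), via trimethylammonium iodide 21 (not isolated)
Conditions: CH2=NMe2+ I− (1.5 equiv), CH2Cl2, rt; then MeI, rt; then aq. NaHCO3, rt
Reagents that add atoms: N,N-dimethylmethyleneiminium iodide, C=[N+](C)C.[I-]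
Why: Mannich reaction of the silyl enol ether with the preformed iminium salt at C1, then N-methylation and elimination of trimethylamine, gives the exocyclic enone (α-methylenation). The bicarbonate elimination is mild enough not to move the double bond into the ring, which would erase C2.

Step 14
Reactants: 22 (2R,5aR,9aS)-2-(bromomethyl)-3-{[(tert-butyldiphenylsilyl)oxy]methyl}-9a-methyl-6-methylidene-5,5a,6,8,9,9a-hexahydro-1-benzoxepin-7(2H)-one
Product: 24 (2R,5aR,9aS)-2-(bromomethyl)-3-{[(tert-butyldiphenylsilyl)oxy]methyl}-6,6,9a-trimethyl-5,5a,6,8,9,9a-hexahydro-1-benzoxepin-7(2H)-one, via lithium enolate 23 (not isolated)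
Conditions: LiBH(s-Bu)3 (1.05 equiv), THF, −78 °C; then MeI (5 equiv), DMPU, −78 to 0 °C
Reagents that add atoms: iodomethane, CI
Why: 1,4-Reduction of the unhindered exocyclic enone turns the methylene into the first methyl group and generates the C1 enolate regiospecifically; C-methylation (reductive alkylation) completes the gem-dimethyl group. No stereocentre is created and C10 is never enolised.

Step 15
Reactants: 24 (2R,5aR,9aS)-2-(bromomethyl)-3-{[(tert-butyldiphenylsilyl)oxy]methyl}-6,6,9a-trimethyl-5,5a,6,8,9,9a-hexahydro-1-benzoxepin-7(2H)-one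
Product: 25 (2R,5aR,7R,9aS)-2-(bromomethyl)-3-{[(tert-butyldiphenylsilyl)oxy]methyl}-6,6,9a-trimethyl-2,5,5a,6,7,8,9,9a-octahydro-1-benzoxepin-7-ol
Conditions: NaBH4, MeOH, 0 °C
Reagents that add atoms: none
Why: Small hydrides attack 2,2-dimethylcyclohexanones along the axial direction. In the chair with O7 axial and the C8 methyl equatorial this is the face of the axial hydrogens at C2 and C9, which should give the equatorial 7R alcohol (OH trans to C2–H and to the C8 methyl).

Step 16
Reactants: 25 (2R,5aR,7R,9aS)-2-(bromomethyl)-3-{[(tert-butyldiphenylsilyl)oxy]methyl}-6,6,9a-trimethyl-2,5,5a,6,7,8,9,9a-octahydro-1-benzoxepin-7-ol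
Product: 27 {[(2R,5aR,7S,9aS)-7-bromo-2-(bromomethyl)-6,6,9a-trimethyl-2,5,5a,6,7,8,9,9a-octahydro-1-benzoxepin-3-yl]methoxy}(tert-butyl)diphenylsilane, via alkoxyphosphonium bromide 26 (not isolated)
Conditions: CBr4, PPh3, 2,6-lutidine, toluene, 0 to 60 °C
Reagents that add atoms: tetrabromomethane, BrC(Br)(Br)Br
Why: Appel reaction: bromide displaces the equatorial oxyphosphonium group of 26 with inversion along the axial trajectory, where only the axial hydrogens at C2 and C9 are in the way, giving the axial 7S bromide cis to C2–H and the C8 methyl. An equatorial leaving group has no anti-periplanar hydrogen, which disfavours E2.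

Step 17
Reactants: 27 {[(2R,5aR,7S,9aS)-7-bromo-2-(bromomethyl)-6,6,9a-trimethyl-2,5,5a,6,7,8,9,9a-octahydro-1-benzoxepin-3-yl]methoxy}(tert-butyl)diphenylsilane
Product: 28 [(2R,5aR,7S,9aS)-7-bromo-2-(bromomethyl)-6,6,9a-trimethyl-2,5,5a,6,7,8,9,9a-octahydro-1-benzoxepin-3-yl]methanol
Conditions: HF·pyridine, pyridine, THF, 0 °C to rt
Reagents that add atoms: none
Why: Fluoride desilylation under acidic conditions; a basic fluoride source is avoided because the liberated alkoxide would displace the neighbouring primary bromide to form a dihydrofuran and the axial bromide could eliminate.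

## Compound list

1 | but-2-yne-1,4-diol | OCC#CCO | starting material
2 | 4-[(tert-butyldiphenylsilyl)oxy]but-2-yn-1-ol | OCC#CCO[Si](c1ccccc1)(c1ccccc1)C(C)(C)C | intermediate
3 | cyclic sodium vinylalanate (1,2-oxaluminole ate complex, Al on the alkene carbon bearing CH2OSi) | [Na+].COCCO[Al-]1(OCCOC)OCC=C1CO[Si](c1ccccc1)(c1ccccc1)C(C)(C)C | intermediate
4 | (2Z)-4-[(tert-butyldiphenylsilyl)oxy]-3-iodobut-2-en-1-ol | OC/C=C(\I)CO[Si](c1ccccc1)(c1ccccc1)C(C)(C)C | intermediate
5 | {[(2Z)-4-bromo-2-iodobut-2-en-1-yl]oxy}(tert-butyl)diphenylsilane | BrC/C=C(\I)CO[Si](c1ccccc1)(c1ccccc1)C(C)(C)C | intermediate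
6 | 3-bromo-4-methylphenol | Cc1ccc(O)cc1Br | starting material
7 | (3-bromo-4-methylphenoxy)(tert-butyl)dimethylsilane | Cc1ccc(O[Si](C)(C)C(C)(C)C)cc1Br | intermediate
8 | {5-[(tert-butyldimethylsilyl)oxy]-2-methylphenyl}magnesium bromide | Cc1ccc(O[Si](C)(C)C(C)(C)C)cc1[Mg]Br | intermediate
9 | tert-butyl{[(2Z)-4-{5-[(tert-butyldimethylsilyl)oxy]-2-methylphenyl}-2-iodobut-2-en-1-yl]oxy}diphenylsilane | Cc1ccc(O[Si](C)(C)C(C)(C)C)cc1C/C=C(\I)CO[Si](c1ccccc1)(c1ccccc1)C(C)(C)C | intermediate
10 | 2-chloro-N-methoxy-N-methylacetamide | CON(C)C(=O)CCl | starting material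
11 | vinyllithium from 9 (Li in place of I, cis to the benzylic CH2) | Cc1ccc(O[Si](C)(C)C(C)(C)C)cc1C/C=C(\[Li])CO[Si](c1ccccc1)(c1ccccc1)C(C)(C)C | intermediate
12 | (3Z)-3-{[(tert-butyldiphenylsilyl)oxy]methyl}-5-{5-[(tert-butyldimethylsilyl)oxy]-2-methylphenyl}-1-chloropent-3-en-2-one | Cc1ccc(O[Si](C)(C)C(C)(C)C)cc1C/C=C(/CO[Si](c1ccccc1)(c1ccccc1)C(C)(C)C)C(=O)CCl | intermediate
13 | (3Z)-1-bromo-3-{[(tert-butyldiphenylsilyl)oxy]methyl}-5-{5-[(tert-butyldimethylsilyl)oxy]-2-methylphenyl}pent-3-en-2-one | Cc1ccc(O[Si](C)(C)C(C)(C)C)cc1C/C=C(/CO[Si](c1ccccc1)(c1ccccc1)C(C)(C)C)C(=O)CBr | intermediate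
14 | (2R,3Z)-1-bromo-3-{[(tert-butyldiphenylsilyl)oxy]methyl}-5-{5-[(tert-butyldimethylsilyl)oxy]-2-methylphenyl}pent-3-en-2-ol | Cc1ccc(O[Si](C)(C)C(C)(C)C)cc1C/C=C(/CO[Si](c1ccccc1)(c1ccccc1)C(C)(C)C)[C@H](CBr)O | intermediate
15 | 3-[(2Z,4R)-5-bromo-3-{[(tert-butyldiphenylsilyl)oxy]methyl}-4-hydroxypent-2-en-1-yl]-4-methylphenol | Cc1ccc(O)cc1C/C=C(/CO[Si](c1ccccc1)(c1ccccc1)C(C)(C)C)[C@H](CBr)O | intermediate
16 | acetoxy(aryloxy)phenyliodane of 15 (phenol oxygen bound to trivalent iodine) | CC(=O)OI(c1ccccc1)Oc1ccc(C)c(C/C=C(/CO[Si](c2ccccc2)(c2ccccc2)C(C)(C)C)[C@H](CBr)O)c1 | intermediate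
17 | (2R,9aS)-2-(bromomethyl)-3-{[(tert-butyldiphenylsilyl)oxy]methyl}-9a-methyl-5,9a-dihydro-1-benzoxepin-7(2H)-one | O=C1C=C2CC=C(CO[Si](c3ccccc3)(c3ccccc3)C(C)(C)C)[C@H](CBr)O[C@@]2(C)C=C1 | intermediate
18 | (2R,9aS)-2-(bromomethyl)-3-{[(tert-butyldiphenylsilyl)oxy]methyl}-9a-methyl-5,8,9,9a-tetrahydro-1-benzoxepin-7(2H)-one | O=C1C=C2CC=C(CO[Si](c3ccccc3)(c3ccccc3)C(C)(C)C)[C@H](CBr)O[C@@]2(C)CC1 | intermediate
19 | (2R,5aR,9aS)-2-(bromomethyl)-3-{[(tert-butyldiphenylsilyl)oxy]methyl}-7-{[dimethyl(phenyl)silyl]oxy}-9a-methyl-2,5,5a,8,9,9a-hexahydro-1-benzoxepine | C[Si](C)(c1ccccc1)OC1=C[C@H]2CC=C(CO[Si](c3ccccc3)(c3ccccc3)C(C)(C)C)[C@H](CBr)O[C@@]2(C)CC1 | intermediate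
20 | Mannich base: the 6-[(dimethylamino)methyl] ketone (C6 epimers) | CN(C)CC1[C@H]2CC=C(CO[Si](c3ccccc3)(c3ccccc3)C(C)(C)C)[C@H](CBr)O[C@@]2(C)CCC1=O | intermediate
21 | trimethylammonium iodide of 20 | C[N+](C)(C)CC1[C@H]2CC=C(CO[Si](c3ccccc3)(c3ccccc3)C(C)(C)C)[C@H](CBr)O[C@@]2(C)CCC1=O.[I-] | intermediate
22 | (2R,5aR,9aS)-2-(bromomethyl)-3-{[(tert-butyldiphenylsilyl)oxy]methyl}-9a-methyl-6-methylidene-5,5a,6,8,9,9a-hexahydro-1-benzoxepin-7(2H)-one | C=C1[C@H]2CC=C(CO[Si](c3ccccc3)(c3ccccc3)C(C)(C)C)[C@H](CBr)O[C@@]2(C)CCC1=O | intermediate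
23 | lithium enolate (6-methyl, C6=C7 enolate of the ring-A ketone) | CC=1[C@H]2CC=C(CO[Si](c3ccccc3)(c3ccccc3)C(C)(C)C)[C@H](CBr)O[C@@]2(C)CCC=1O[Li] | intermediate
24 | (2R,5aR,9aS)-2-(bromomethyl)-3-{[(tert-butyldiphenylsilyl)oxy]methyl}-6,6,9a-trimethyl-5,5a,6,8,9,9a-hexahydro-1-benzoxepin-7(2H)-one | CC1(C)[C@H]2CC=C(CO[Si](c3ccccc3)(c3ccccc3)C(C)(C)C)[C@H](CBr)O[C@@]2(C)CCC1=O | intermediate
25 | (2R,5aR,7R,9aS)-2-(bromomethyl)-3-{[(tert-butyldiphenylsilyl)oxy]methyl}-6,6,9a-trimethyl-2,5,5a,6,7,8,9,9a-octahydro-1-benzoxepin-7-ol | CC1(C)[C@H]2CC=C(CO[Si](c3ccccc3)(c3ccccc3)C(C)(C)C)[C@H](CBr)O[C@@]2(C)CC[C@H]1O | intermediate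
26 | 7-O-triphenylphosphonium bromide of 25 | CC1(C)[C@H]2CC=C(CO[Si](c3ccccc3)(c3ccccc3)C(C)(C)C)[C@H](CBr)O[C@@]2(C)CC[C@H]1O[P+](c1ccccc1)(c1ccccc1)c1ccccc1.[Br-] | intermediate
27 | {[(2R,5aR,7S,9aS)-7-bromo-2-(bromomethyl)-6,6,9a-trimethyl-2,5,5a,6,7,8,9,9a-octahydro-1-benzoxepin-3-yl]methoxy}(tert-butyl)diphenylsilane | CC1(C)[C@H]2CC=C(CO[Si](c3ccccc3)(c3ccccc3)C(C)(C)C)[C@H](CBr)O[C@@]2(C)CC[C@@H]1Br | intermediate
28 | [(2R,5aR,7S,9aS)-7-bromo-2-(bromomethyl)-6,6,9a-trimethyl-2,5,5a,6,7,8,9,9a-octahydro-1-benzoxepin-3-yl]methanol | CC1(C)[C@H]2CC=C(CO)[C@H](CBr)O[C@@]2(C)CC[C@@H]1Br | target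

## Step count and least certain steps

Total: 17 steps. Longest linear sequence: 16 steps (1 → 28 through steps 1–3 and 5–17; step 4 is a one-step side branch).

**Step 10 (key step, proposed new method).** Two processes may defeat it. Capture of the cation by acetate, or proton loss from the C8 methyl, may be faster than closure of a seven-membered ring. Facial selectivity at C8 may also be poor, because the A(1,2) argument that puts CH2Br pseudo-axial is opposed by a contact between CH2Br and the C8 methyl that grows as C8 pyramidalises.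

Fallback with known reactions, from 13 back to 17: the C8–O bond is made first by the established oxidation of a 4-alkylphenol to a para-quinol, and ring B is then closed at C6.
- Reduction of 13 with the S oxazaborolidine would give the 2S bromohydrin F1.
- K2CO3 in methanol would close it to the epoxide and remove the aryl silyl group, giving epoxy phenol F2.
- PhI(OAc)2 in aqueous acetonitrile would give the para-quinol F3 as both C8 epimers.
- Camphorsulfonic acid in CH2Cl2 would let the tertiary hydroxyl open the vinyl-activated epoxide at its allylic carbon C6 with inversion (7-exo), giving hydroxymethyl dienone F4 and its C8 epimer, to be separated.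
- Appel bromination of F4 would give 17.

The cost is that C8 forms without facial control, so at most half of the material reaches 17, and attack at C4 with allylic transposition would have to be excluded.

**Step 12.** Hydride may be delivered to the wrong face of C2 (trans ring fusion) if ring A prefers the half-chair with the C8 methyl pseudo-axial, or the β,β-disubstituted enone may react sluggishly.

Fallback, from 18 back to 19: the hydrogen is delivered intramolecularly.
- 1,2-Reduction of 18 with LiBH(s-Bu)3, expected from the face away from the pseudo-axial C9–H, would give allylic alcohol F5 with the hydroxyl cis to the C8 methyl.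
- Hydroxyl-directed hydrogenation with [Rh(nbd)(dppb)]BF4 would add hydrogen to C2 from the face of that hydroxyl, giving saturated alcohol F6.
- Dess–Martin oxidation would give ketone F7.
- Silylation under equilibrating conditions (PhMe2SiCl, NaI, Et3N, MeCN) should give 19, since cis-fused cyclohexanones of this kind enolise toward the ring fusion.

**Step 16.** Displacement at a secondary carbon next to a quaternary one is slow, and the oxyphosphonium ion may instead ionise with ring contraction or eliminate.

Fallback, from 25 back to 27: the leaving group is made and isolated first. Tf2O and pyridine at −20 °C would give triflate F8, which would be displaced by Bu4NBr in toluene at room temperature with inversion under non-ionising conditions.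

**Step 7.** The halide exchange is an equilibrium, and residual chloro ketone would be hard to separate and would carry a chloromethyl analogue through the route.

Fallback, from 9 back to 13: the bromine is introduced by enolate chemistry.
- Vinyllithium 11 would be acylated with N-methoxy-N-methylacetamide to give methyl ketone F9.
- Kinetic enolisation with LiN(SiMe3)2 and trapping with Me3SiCl would give silyl enol ether F10.
- N-Bromosuccinimide at −78 °C would give 13.

## Further compounds

F1 | step 10 | (2S,3Z)-1-bromo-3-{[(tert-butyldiphenylsilyl)oxy]methyl}-5-{5-[(tert-butyldimethylsilyl)oxy]-2-methylphenyl}pent-3-en-2-ol | Cc1ccc(O[Si](C)(C)C(C)(C)C)cc1C/C=C(/CO[Si](c1ccccc1)(c1ccccc1)C(C)(C)C)[C@@H](CBr)O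
F2 | step 10 | 3-[(2Z)-4-[(tert-butyldiphenylsilyl)oxy]-3-[(2S)-oxiran-2-yl]but-2-en-1-yl]-4-methylphenol | Cc1ccc(O)cc1C/C=C(/CO[Si](c1ccccc1)(c1ccccc1)C(C)(C)C)[C@H]1CO1
F3 | step 10 | 4-hydroxy-4-methyl-3-[(2Z)-4-[(tert-butyldiphenylsilyl)oxy]-3-[(2S)-oxiran-2-yl]but-2-en-1-yl]cyclohexa-2,5-dien-1-one (both C4 epimers) | CC1(O)C=CC(=O)C=C1C/C=C(/CO[Si](c1ccccc1)(c1ccccc1)C(C)(C)C)[C@H]1CO1
F4 | step 10 | (2R,9aS)-3-{[(tert-butyldiphenylsilyl)oxy]methyl}-2-(hydroxymethyl)-9a-methyl-5,9a-dihydro-1-benzoxepin-7(2H)-one | O=C1C=C2CC=C(CO[Si](c3ccccc3)(c3ccccc3)C(C)(C)C)[C@H](CO)O[C@@]2(C)C=C1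
F5 | step 12 | (2R,7S,9aS)-2-(bromomethyl)-3-{[(tert-butyldiphenylsilyl)oxy]methyl}-9a-methyl-2,5,7,8,9,9a-hexahydro-1-benzoxepin-7-ol | O[C@@H]1C=C2CC=C(CO[Si](c3ccccc3)(c3ccccc3)C(C)(C)C)[C@H](CBr)O[C@@]2(C)CC1
F6 | step 12 | (2R,5aR,7S,9aS)-2-(bromomethyl)-3-{[(tert-butyldiphenylsilyl)oxy]methyl}-9a-methyl-2,5,5a,6,7,8,9,9a-octahydro-1-benzoxepin-7-ol | O[C@@H]1C[C@H]2CC=C(CO[Si](c3ccccc3)(c3ccccc3)C(C)(C)C)[C@H](CBr)O[C@@]2(C)CC1
F7 | step 12 | (2R,5aR,9aS)-2-(bromomethyl)-3-{[(tert-butyldiphenylsilyl)oxy]methyl}-9a-methyl-5,5a,6,8,9,9a-hexahydro-1-benzoxepin-7(2H)-one | O=C1C[C@H]2CC=C(CO[Si](c3ccccc3)(c3ccccc3)C(C)(C)C)[C@H](CBr)O[C@@]2(C)CC1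
F8 | step 16 | (2R,5aR,7R,9aS)-2-(bromomethyl)-3-{[(tert-butyldiphenylsilyl)oxy]methyl}-6,6,9a-trimethyl-2,5,5a,6,7,8,9,9a-octahydro-1-benzoxepin-7-yl trifluoromethanesulfonate | CC1(C)[C@H]2CC=C(CO[Si](c3ccccc3)(c3ccccc3)C(C)(C)C)[C@H](CBr)O[C@@]2(C)CC[C@H]1OS(=O)(=O)C(F)(F)F
F9 | step 7 | (3Z)-3-{[(tert-butyldiphenylsilyl)oxy]methyl}-5-{5-[(tert-butyldimethylsilyl)oxy]-2-methylphenyl}pent-3-en-2-one | Cc1ccc(O[Si](C)(C)C(C)(C)C)cc1C/C=C(/CO[Si](c1ccccc1)(c1ccccc1)C(C)(C)C)C(C)=O
F10 | step 7 | tert-butyl{[(2Z)-4-{5-[(tert-butyldimethylsilyl)oxy]-2-methylphenyl}-2-{1-[(trimethylsilyl)oxy]ethenyl}but-2-en-1-yl]oxy}diphenylsilane | Cc1ccc(O[Si](C)(C)C(C)(C)C)cc1C/C=C(/CO[Si](c1ccccc1)(c1ccccc1)C(C)(C)C)C(=C)O[Si](C)(C)C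
A1 | alternative 1 | cis-fused 7-bromo-6,6,9a-trimethyloctahydro-1-benzoxepin-2(3H)-one | CC1(C)[C@H]2CCCC(=O)O[C@@]2(C)CC[C@@H]1Br
A2 | alternative 1 | cis-fused 6-bromo-5,5,8a-trimethyloctahydronaphthalen-1(2H)-one | CC1(C)[C@H]2CCCC(=O)[C@@]2(C)CC[C@@H]1Br
A3 | alternative 2 | cis-fused ethyl 7-[(tert-butyldimethylsilyl)oxy]-6,6,9a-trimethyl-3-oxodecahydro-1-benzoxepine-2-carboxylate | CC1(C)[C@H]2CCC(=O)C(C(=O)OCC)O[C@@]2(C)CC[C@H]1O[Si](C)(C)C(C)(C)C
A4 | alternative 2 | ethyl 5-{4-[(tert-butyldimethylsilyl)oxy]-2-hydroxy-2,6,6-trimethylcyclohexyl}-2-diazo-3-oxopentanoate | CC1(C)[C@@H](CCC(=O)C(=[N+]=[N-])C(=O)OCC)[C@@](C)(O)CC[C@H]1O[Si](C)(C)C(C)(C)C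
A5 | alternative 3 | cis-fused 3-[(benzyloxy)methyl]-2-(bromomethyl)-7-[(tert-butyldimethylsilyl)oxy]-6,6,9a-trimethyl-2,5,5a,6,7,8,9,9a-octahydro-1-benzoxepine (C7 epimeric to the bromide) | CC1(C)[C@H]2CC=C(COCc3ccccc3)[C@H](CBr)O[C@@]2(C)CC[C@H]1O[Si](C)(C)C(C)(C)C
A6 | alternative 3 | 2-[(2Z,4R)-3-[(benzyloxy)methyl]-5-bromo-4-hydroxypent-2-en-1-yl]-4-[(tert-butyldimethylsilyl)oxy]-3,3-dimethylcyclohexan-1-one | CC1(C)[C@@H](C/C=C(/COCc2ccccc2)[C@H](CBr)O)C(=O)CC[C@H]1O[Si](C)(C)C(C)(C)C
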